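**Retrosynthetic overview**
1. Feature: the benzene ring C4a–C5–C6–C7–C8–C8a is a hydroquinone monoether (O1 on C8a, free OH on C6, para to each other). O1 is tied back to the neighbouring ring carbon C4a by C2–C3–C4 (dihydropyran ring). A chromium alkoxycarbene + alkyne + CO benzannulation gives this pattern when the alkyne hangs on the carbene oxygen.
2. Key disconnection: C8a–C4a, C5–C6 and C6–C7 are cut together, which opens both rings to a pentacarbonylchromium (tert-alkoxy)(isopropenyl)carbene. In the forward direction the dihydropyran closes first (alkyne insertion) and the benzene ring second (CO insertion, 6π closure), in one operation.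
3. O1–C8a: the carbene complex is assembled from the tertiary alkynol and an acetoxy(isopropenyl)carbene complex made from 2-bromopropene and Cr(CO)6.
4. C4–C4a and C2: acetylide displacement on the epoxy triflate of ω-silyloxygeranylgeraniol, then hydride opening. C2 (R) is set by Sharpless epoxidation with D-(−)-tartrate.
5. C13': SeO2 hydroxylation of geranylgeranyl acetate at the start. It is raised to the acid (MnO2, Pinnick) after both rings stand, with the phenol masked as acetate.

Key step: step 9

Remark (assumption): isomerically pure (E,E,E)-geranylgeraniol is taken as a commercial starting material.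
Remark (numbering and notation): chroman numbering (O1, C2–C8a, chain C1'–C13') is used for all late compounds. Geranylgeraniol C1, C2, C3 and C16 become C4, C3, C2 and C13'. Carbonyl ligands are written M=C=O in SMILES, and the η6-arene chromium complex is written as arene and Cr(CO)3 joined by a dot.

Step 1
Reactants: 1 (E,E,E)-geranylgeraniol
Product: 2 (E,E,E)-geranylgeranyl acetate
Conditions: Ac2O, pyridine, DMAP (cat.), CH2Cl2, 0 °C → rt
Reagents that add atoms: acetic anhydride CC(=O)OC(C)=O
Why: Routine DMAP-catalysed O-acetylation, which masks the C1 hydroxyl and makes the C2=C3 alkene electron-poor, so that it stays out of the selenium ene reaction of step 2.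

Step 2
Reactants: 2 (E,E,E)-geranylgeranyl acetate
Product: 3 (2E,6E,10E,14E)-16-hydroxygeranylgeranyl acetate
Conditions: SeO2 (cat.), t-BuOOH, salicylic acid (cat.), CH2Cl2, 0 °C → rt, stopped at partial conversion, recovered 2 recycled
Reagents that add atoms: selenium dioxide O=[Se]=O (hands over the oxygen), tert-butyl hydroperoxide CC(C)(C)OO (restores it)
Why: Riley-type allylic hydroxylation (ene reaction, then [2,3]-sigmatropic shift) prefers the least hindered terminal gem-dimethyl alkene and oxidises the methyl group trans to the chain, so the 14E (later 11'E) geometry follows from the mechanism.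

Step 3
Reactants: 3 (2E,6E,10E,14E)-16-hydroxygeranylgeranyl acetate
Product: 4 (2E,6E,10E,14E)-16-(tert-butyldimethylsilyloxy)geranylgeranyl acetate
Conditions: TBSCl, imidazole, DMF, 0 °C → rt
Reagents that add atoms: tert-butyldimethylsilyl chloride CC(C)(C)[Si](C)(C)Cl
Why: Standard imidazole-promoted silylation of a primary allylic alcohol, giving an ether that withstands methanolysis, titanium/peroxide, triflation, acetylide, borohydride and the neutral chromium chemistry.

Step 4
Reactants: 4 (2E,6E,10E,14E)-16-(tert-butyldimethylsilyloxy)geranylgeranyl acetate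
Product: 5 (2E,6E,10E,14E)-16-(tert-butyldimethylsilyloxy)geranylgeraniol
Conditions: K2CO3 (cat.), MeOH, rt
Reagents that add atoms: none
Why: Base-catalysed transesterification (Zemplén-type methanolysis) removes the acetate and leaves the silyl ether and all four E alkenes untouched.

Step 5
Reactants: 5 (2E,6E,10E,14E)-16-(tert-butyldimethylsilyloxy)geranylgeraniol
Product: 6 (2R,3R)-2,3-epoxide of 5
Conditions: Ti(OiPr)4 (cat.), D-(−)-diisopropyl tartrate (cat.), t-BuOOH (decane), 4 Å MS, CH2Cl2, −20 °C
Reagents that add atoms: tert-butyl hydroperoxide CC(C)(C)OO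
Why: In the Katsuki–Sharpless asymmetric epoxidation only the alkene with a free allylic hydroxyl binds to titanium, and with the D-(−)-tartrate an E allylic alcohol of the geraniol type is oxidised on the face that gives the (2R,3R)-epoxide, whose C3–O bond becomes the C2–O1 bond of the target with R configuration.

Step 6
Reactants: 6 (2R,3R)-2,3-epoxide of 5; 7 trimethylsilylacetylene
Product: 10 (2R,3R)-epoxy silylalkyne (CH2OH of 6 replaced by CH2C≡CSiMe3), via lithium trimethylsilylacetylide 8 (not isolated), via epoxy triflate 9 (not isolated)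
Conditions: 6, Tf2O, 2,6-lutidine, CH2Cl2, −78 °C, cold aqueous wash; 7, n-BuLi, THF, −78 °C; crude triflate added, DMPU, −78 → −20 °C
Reagents that add atoms: none
Why: SN2 displacement of a primary 2,3-epoxy triflate by a lithium acetylide at low temperature forms C4–C4a, and the epoxide is kept closed here because a free 3-hydroxy sulfonate would be deprotonated by the acetylide and could close to an oxetane.

Step 7
Reactants: 10 (2R,3R)-epoxy silylalkyne
Product: 12 (5R,8E,12E,16E)-18-(tert-butyldimethylsilyloxy)-5,9,13,17-tetramethyloctadeca-8,12,16-trien-1-yn-5-ol, via silylalkynyl tertiary alcohol 11 (not isolated)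
Conditions: LiEt3BH, THF, 0 °C → rt; then MeOH, K2CO3 (cat.), rt
Reagents that add atoms: none
Why: Super-Hydride opens the trisubstituted epoxide by SN2 attack at its less substituted carbon, so the tertiary C–O bond and its R configuration are kept, and basic methanol then effects the usual protodesilylation of the alkynylsilane.

Step 8
Reactants: 13 2-bromopropene; 14 chromium hexacarbonyl
Product: 17 tetramethylammonium pentacarbonyl(1-oxido-2-methylprop-2-enylidene)chromate, via isopropenyllithium 15 (not isolated), via lithium acyl chromate 16 (not isolated)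
Conditions: 13, t-BuLi (2 equiv), Et2O, −78 °C; 14, Et2O, 0 °C → rt; Me4NBr, degassed H2O, extraction into CH2Cl2
Reagents that add atoms: tetramethylammonium bromide C[N+](C)(C)C.[Br-]
Why: This is the Fischer carbene route (bromine–lithium exchange, addition of the alkenyllithium to a carbonyl ligand), and cation metathesis turns the lithium acylate into a storable ammonium salt that can be O-acylated cleanly.

Step 9
Reactants: 12 (5R,8E,12E,16E)-18-(tert-butyldimethylsilyloxy)-5,9,13,17-tetramethyloctadeca-8,12,16-trien-1-yn-5-ol; 17 tetramethylammonium pentacarbonyl(1-oxido-2-methylprop-2-enylidene)chromate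
Product: 21 (R)-13'-(tert-butyldimethylsilyloxy)-δ-tocotrienol, via acetoxycarbene complex 18 (not isolated), via tertiary alkoxycarbene complex 19 (not isolated), via tricarbonylchromium arene complex 20 (not isolated)
Conditions: 17 (2 equiv), AcBr (1.9 equiv), CH2Cl2, −40 °C; 12, −40 → −5 °C; cold aq NaHCO3 wash, solvent change at 0 °C; degassed THF (0.005 M), Ar, 45 °C; then air, Et2O, rt
Reagents that add atoms: none
Why: Proposed new method: acetyl bromide O-acylates 17 to the acetoxycarbene 18, a mixed-anhydride analogue whose carbene carbon should take up the tertiary alcohol 12 by addition–elimination without touching the C2–O bond; this alcoholysis is established only for primary and hindered secondary alcohols, and the closest known reaction type for the whole operation is that alcoholysis followed by the intramolecular Dötz benzannulation of alkynyloxy(aryl)carbene chromium complexes. On warming, 19 should lose a cis CO, bind the tethered alkyne and insert it into Cr=C8a (bond C8a–C4a), shift CO onto the new carbene carbon C5 (bond C5–C6) to give a dienylketene, and close by 6π electrocyclisation onto the isopropenyl CH2 (bond C6–C7), after which tautomerisation gives the chromanol as its Cr(CO)3 complex 20, which air frees from the metal. The dihydropyran ring (O1–C2–C3–C4–C4a–C8a) closes by the intramolecular alkyne insertion, helped by the geminal substitution at C2 (Thorpe–Ingold effect), and the benzene ring closes by the ketene electrocyclisation. No stereocentre is formed: C2 comes from step 5, its C–O bond is never broken, and the bicarbonate wash, the neutral medium and the low temperature are chosen to keep the tertiary alkoxy group from ionising or eliminating, which is also why 19 is not put on silica. The regiochemistry needed is the reverse of the intermolecular preference (substituted alkyne carbon on C8a, alkyne CH next to C6); the three-carbon link through O1 cannot reach the other orientation, high dilution shuts off the intermolecular reaction, and the methyl group ends on C8 because the isopropenyl α-carbon carries it. The C3'=C4' alkene hangs from C2 at the same distance as the alkyne, but a trisubstituted alkene is a far poorer ligand for the Cr(CO)4 fragment than a terminal alkyne, so cyclopropanation should not compete.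

Step 10
Reactants: 21 (R)-13'-(tert-butyldimethylsilyloxy)-δ-tocotrienol
Product: 22 6-O-acetate of 21
Conditions: Ac2O, Et3N, DMAP (cat.), CH2Cl2, 0 °C → rt
Reagents that add atoms: acetic anhydride CC(=O)OC(C)=O
Why: Routine DMAP-catalysed phenol acetylation, needed because the free chromanol is an easily oxidised hydroquinone monoether that would not tolerate MnO2 and chlorite/HOCl.

Step 11
Reactants: 22 6-O-acetate of 21
Product: 23 (R)-13'-hydroxy-δ-tocotrienol 6-O-acetate
Conditions: HF·pyridine, pyridine, THF, 0 °C → rt
Reagents that add atoms: none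
Why: Fluoride-driven silyl ether cleavage in a buffered, weakly acidic medium, chosen over basic TBAF because that reagent can cleave aryl acetates.

Step 12
Reactants: 23 (R)-13'-hydroxy-δ-tocotrienol 6-O-acetate
Product: 24 (R,11'E)-13'-oxo-δ-tocotrienol 6-O-acetate (enal)
Conditions: MnO2 (activated, excess), CH2Cl2, rt
Reagents that add atoms: none
Why: MnO2 oxidation is selective for the primary allylic alcohol and stops at the enal without E/Z isomerisation, leaving the isolated alkenes and the aryl acetate alone.

Step 13
Reactants: 24 (R,11'E)-13'-oxo-δ-tocotrienol 6-O-acetate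
Product: 25 garcinoic acid 6-O-acetate
Conditions: NaClO2, NaH2PO4, 2-methyl-2-butene (large excess), t-BuOH/H2O, 0 °C → rt
Reagents that add atoms: sodium chlorite [Na+].[O-]Cl=O
Why: The Pinnick oxidation converts α,β-unsaturated aldehydes into the acids with retention of geometry, and the large excess of 2-methyl-2-butene intercepts HOCl before it can add to the chain alkenes or chlorinate the acetylated arene.

Step 14
Reactants: 25 garcinoic acid 6-O-acetate
Product: 26 garcinoic acid
Conditions: LiOH, degassed THF/H2O, Ar, 0 °C → rt; then 1 M HCl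
Reagents that add atoms: none
Why: Saponification of the aryl acetate is fast under mild base, air is excluded because the phenolate is oxidisable, and acidification returns the free acid with C2 and the three E alkenes unchanged.

**Compound list**
1 | (E,E,E)-geranylgeraniol | CC(C)=CCC/C(C)=C/CC/C(C)=C/CC/C(C)=C/CO | starting material
2 | (E,E,E)-geranylgeranyl acetate | CC(C)=CCC/C(C)=C/CC/C(C)=C/CC/C(C)=C/COC(C)=O | intermediate
3 | (2E,6E,10E,14E)-16-hydroxygeranylgeranyl acetate | OC/C(C)=C/CC/C(C)=C/CC/C(C)=C/CC/C(C)=C/COC(C)=O | intermediate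
4 | (2E,6E,10E,14E)-16-(tert-butyldimethylsilyloxy)geranylgeranyl acetate | CC(C)(C)[Si](C)(C)OC/C(C)=C/CC/C(C)=C/CC/C(C)=C/CC/C(C)=C/COC(C)=O | intermediate
5 | (2E,6E,10E,14E)-16-(tert-butyldimethylsilyloxy)geranylgeraniol | CC(C)(C)[Si](C)(C)OC/C(C)=C/CC/C(C)=C/CC/C(C)=C/CC/C(C)=C/CO | intermediate
6 | (2R,3R)-2,3-epoxide of 5 | CC(C)(C)[Si](C)(C)OC/C(C)=C/CC/C(C)=C/CC/C(C)=C/CC[C@@]1(C)O[C@@H]1CO | intermediate
7 | trimethylsilylacetylene | C#C[Si](C)(C)C | starting material
8 | lithium trimethylsilylacetylide | [Li]C#C[Si](C)(C)C | intermediate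
9 | (2R,3R)-epoxy triflate (triflate of 6) | CC(C)(C)[Si](C)(C)OC/C(C)=C/CC/C(C)=C/CC/C(C)=C/CC[C@@]1(C)O[C@@H]1COS(=O)(=O)C(F)(F)F | intermediate
10 | (2R,3R)-epoxy silylalkyne | CC(C)(C)[Si](C)(C)OC/C(C)=C/CC/C(C)=C/CC/C(C)=C/CC[C@@]1(C)O[C@@H]1CC#C[Si](C)(C)C | intermediate
11 | (R)-tertiary alcohol with 4-(trimethylsilyl)but-3-ynyl arm | CC(C)(C)[Si](C)(C)OC/C(C)=C/CC/C(C)=C/CC/C(C)=C/CC[C@](C)(CCC#C[Si](C)(C)C)O | intermediate
12 | (5R,8E,12E,16E)-18-(tert-butyldimethylsilyloxy)-5,9,13,17-tetramethyloctadeca-8,12,16-trien-1-yn-5-ol | CC(C)(C)[Si](C)(C)OC/C(C)=C/CC/C(C)=C/CC/C(C)=C/CC[C@](C)(CCC#C)O | intermediate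
13 | 2-bromopropene | CC(Br)=C | starting material
14 | chromium hexacarbonyl | O=C=[Cr](=C=O)(=C=O)(=C=O)(=C=O)=C=O | starting material
15 | isopropenyllithium | [Li]C(C)=C | intermediate
16 | lithium pentacarbonyl(1-oxido-2-methylprop-2-enylidene)chromate | [Li+].[O-]C(C(C)=C)=[Cr](=C=O)(=C=O)(=C=O)(=C=O)=C=O | intermediate
17 | tetramethylammonium pentacarbonyl(1-oxido-2-methylprop-2-enylidene)chromate | C[N+](C)(C)C.[O-]C(C(C)=C)=[Cr](=C=O)(=C=O)(=C=O)(=C=O)=C=O | intermediate
18 | pentacarbonyl[acetoxy(isopropenyl)carbene]chromium | CC(=O)OC(C(C)=C)=[Cr](=C=O)(=C=O)(=C=O)(=C=O)=C=O | intermediate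
19 | pentacarbonyl[(tert-alkoxy)(isopropenyl)carbene]chromium; the alkoxy carbon is C2 (R) with methyl, but-3-ynyl arm and the silyloxy trienyl chain | C/C(=C\CC/C(C)=C/CC[C@](C)(CCC#C)OC(C(C)=C)=[Cr](=C=O)(=C=O)(=C=O)(=C=O)=C=O)CC/C=C(\C)CO[Si](C)(C)C(C)(C)C | intermediate
20 | η6-tricarbonylchromium complex of 21 (either arene face) | C/C(=C\CC/C(C)=C/CC[C@]1(C)CCc2cc(O)cc(C)c2O1)CC/C=C(\C)CO[Si](C)(C)C(C)(C)C.O=C=[Cr](=C=O)=C=O | intermediate
21 | (R)-13'-(tert-butyldimethylsilyloxy)-δ-tocotrienol | C/C(=C\CC/C(C)=C/CC[C@]1(C)CCc2cc(O)cc(C)c2O1)CC/C=C(\C)CO[Si](C)(C)C(C)(C)C | intermediate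
22 | 6-O-acetate of 21 | C/C(=C\CC/C(C)=C/CC[C@]1(C)CCc2cc(OC(C)=O)cc(C)c2O1)CC/C=C(\C)CO[Si](C)(C)C(C)(C)C | intermediate
23 | (R)-13'-hydroxy-δ-tocotrienol 6-O-acetate | C/C(=C\CC/C(C)=C/CC[C@]1(C)CCc2cc(OC(C)=O)cc(C)c2O1)CC/C=C(\C)CO | intermediate
24 | (R,11'E)-13'-oxo-δ-tocotrienol 6-O-acetate | C/C(=C\CC/C(C)=C/CC[C@]1(C)CCc2cc(OC(C)=O)cc(C)c2O1)CC/C=C(\C)C=O | intermediate
25 | garcinoic acid 6-O-acetate | C/C(=C\CC/C(C)=C/CC[C@]1(C)CCc2cc(OC(C)=O)cc(C)c2O1)CC/C=C(\C)C(=O)O | intermediate
26 | garcinoic acid, (2R) | C/C(=C\CC/C(C)=C/CC[C@]1(C)CCc2cc(O)cc(C)c2O1)CC/C=C(\C)C(=O)O | target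

**Step count**
Total step count: 14. Longest linear sequence: 13 (steps 1–7 and 9–14; step 8 is a one-step branch).

**Steps most likely to fail**

Step 9.
- What may go wrong: The hindered tertiary hydroxyl may add to the acetoxycarbene more slowly than that complex decays, or it may be acetylated at the acyl carbon instead.
  - On warming, the tertiary alkoxy group may leave by ionisation or elimination.
  - After alkyne insertion, the vinylcarbene may follow channels that do not take up CO.
- Fallback: It uses known reactions only, runs from 6 back to 21, and makes the O1–C8a bond with palladium.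
  - Appel-type iodination of 6 (I2, PPh3, imidazole) gives the epoxy iodide F1. Zinc dust in ethanol opens it reductively to the (R)-vinyl carbinol F2 with the tertiary C–O bond intact.
  - In parallel, commercial 2-bromo-1-iodo-3-methylbenzene is borylated at its only unhindered C–H ([Ir(OMe)(cod)]2, dtbpy, B2pin2) to the aryl pinacol boronate F3. This is oxidised (NaBO3) to 4-bromo-3-iodo-5-methylphenol F4 and acylated (PivCl, Et3N) to the aryl pivalate F5.
  - 9-BBN adds only to the vinyl group of F2 to give the B-alkyl borane F6. Suzuki–Miyaura coupling at the C–I bond of F5 (PdCl2(dppf), K3PO4, THF/DMF/H2O) then gives the bromoaryl tertiary alcohol F7.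
  - Buchwald–Hartwig-type intramolecular C–O coupling (Pd(OAc)2, bulky di-tert-butyl biaryl phosphine, Cs2CO3, toluene, 80 °C) closes the pyran with retention at C2 to the chroman pivalate F8. DIBAL-H at −78 °C removes the pivalate and gives 21.

Step 2.
- What may go wrong: The selenium reagent may attack the two internal trisubstituted alkenes as well as the terminal one. The product may also be oxidised further to the enal, so that material is lost on separation.
- Fallback: It runs from 2 back to 3 and rebuilds the chain end instead of oxidising a C–H bond.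
  - NBS in aqueous THF at 0 °C, where the folded chain exposes mainly its end, gives the terminal bromohydrin F9.
  - DBU closes it to the terminal epoxide F10 without harming the acetate.
  - Periodic acid in aqueous ether cleaves the epoxide to the trisnor aldehyde F11.
  - Wittig reaction with the stabilised ylide 2-(triphenylphosphoranylidene)propanal (E-selective) gives the enal F12. Luche reduction (NaBH4, CeCl3, MeOH, 0 °C) then gives 3.

Step 6.
- What may go wrong: The epoxy triflate may decompose (ionisation assisted by the epoxide oxygen, alkylation of the pyridine base) before the acetylide reaches it.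
- Fallback: It runs from 6 back to 12, replaces steps 6 and 7, and opens the epoxide first.
  - Hydroxyl-directed Red-Al reduction (THF, 0 °C) delivers hydride to the epoxide carbon next to CH2OH and gives the (R)-1,3-diol F13.
  - TsCl/Et3N sulfonylates only the primary hydroxyl to the hydroxy tosylate F14.
  - TMSOTf/2,6-lutidine caps the tertiary hydroxyl as the silyl ether tosylate F15, so that no alkoxide can close an oxetane.
  - Acetylide 8 in THF/DMPU displaces the tosylate to the bis(trimethylsilyl) compound F16. K2CO3 in methanol removes both trimethylsilyl groups and gives 12.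

**Further compounds**
F1 | step 9 | epoxy iodide (CH2OH of 6 replaced by CH2I, spatial arrangement unchanged) | CC(C)(C)[Si](C)(C)OC/C(C)=C/CC/C(C)=C/CC/C(C)=C/CC[C@@]1(C)O[C@@H]1CI
F2 | step 9 | (R)-vinyl carbinol (16-silyloxygeranyllinalool) | CC(C)(C)[Si](C)(C)OC/C(C)=C/CC/C(C)=C/CC/C(C)=C/CC[C@](C)(C=C)O
F3 | step 9 | 2-(4-bromo-3-iodo-5-methylphenyl)-4,4,5,5-tetramethyl-1,3,2-dioxaborolane | Cc1cc(B2OC(C)(C)C(C)(C)O2)cc(I)c1Br
F4 | step 9 | 4-bromo-3-iodo-5-methylphenol | Cc1cc(O)cc(I)c1Br
F5 | step 9 | 4-bromo-3-iodo-5-methylphenyl pivalate | Cc1cc(OC(=O)C(C)(C)C)cc(I)c1Br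
F6 | step 9 | B-alkyl-9-BBN adduct of F2 | CC(C)(C)[Si](C)(C)OC/C(C)=C/CC/C(C)=C/CC/C(C)=C/CC[C@](C)(CCB1C2CCCC1CCC2)O
F7 | step 9 | (R)-bromoaryl tertiary alcohol | CC(C)(C)[Si](C)(C)OC/C(C)=C/CC/C(C)=C/CC/C(C)=C/CC[C@](C)(CCc1cc(OC(=O)C(C)(C)C)cc(C)c1Br)O
F8 | step 9 | 6-O-pivalate of 21 | C/C(=C\CC/C(C)=C/CC[C@]1(C)CCc2cc(OC(=O)C(C)(C)C)cc(C)c2O1)CC/C=C(\C)CO[Si](C)(C)C(C)(C)C
F9 | step 2 | 14-bromo-15-hydroxy-14,15-dihydrogeranylgeranyl acetate (racemic at C14) | CC(C)(O)C(Br)CC/C(C)=C/CC/C(C)=C/CC/C(C)=C/COC(C)=O
F10 | step 2 | 14,15-epoxygeranylgeranyl acetate (racemic at C14) | CC1(C)OC1CC/C(C)=C/CC/C(C)=C/CC/C(C)=C/COC(C)=O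
F11 | step 2 | (2E,6E,10E)-3,7,11-trimethyl-14-oxotetradeca-2,6,10-trienyl acetate | O=CCC/C(C)=C/CC/C(C)=C/CC/C(C)=C/COC(C)=O
F12 | step 2 | (2E,6E,10E,14E)-16-oxogeranylgeranyl acetate | O=C/C(C)=C/CC/C(C)=C/CC/C(C)=C/CC/C(C)=C/COC(C)=O
F13 | step 6 | (3R,6E,10E,14E)-16-(tert-butyldimethylsilyloxy)-3,7,11,15-tetramethylhexadeca-6,10,14-triene-1,3-diol | CC(C)(C)[Si](C)(C)OC/C(C)=C/CC/C(C)=C/CC/C(C)=C/CC[C@](C)(CCO)O
F14 | step 6 | primary tosylate of F13 | CC(C)(C)[Si](C)(C)OC/C(C)=C/CC/C(C)=C/CC/C(C)=C/CC[C@](C)(CCOS(=O)(=O)c1ccc(C)cc1)O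
F15 | step 6 | tertiary trimethylsilyl ether of F14 | CC(C)(C)[Si](C)(C)OC/C(C)=C/CC/C(C)=C/CC/C(C)=C/CC[C@](C)(CCOS(=O)(=O)c1ccc(C)cc1)O[Si](C)(C)C
F16 | step 6 | O,C-bis(trimethylsilyl) derivative of 12 | CC(C)(C)[Si](C)(C)OC/C(C)=C/CC/C(C)=C/CC/C(C)=C/CC[C@](C)(CCC#C[Si](C)(C)C)O[Si](C)(C)C
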